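Start from the late end of the run, where the untrapped substrate sits in forms that trade among themselves, and ask how the charge divides there.

    capture agent + adduct → trapped intermediate (k1 = 0.31 M⁻¹ s⁻¹)
    gas ⇌ coupling partner, rate k2*(csat - [coupling partner]) (k2 = 0.21 s⁻¹, csat = 83 mM)
    adduct ⇌ product (K3 = 40, k3 = 0.079 s⁻¹)
    substrate + coupling partner ⇌ adduct (K4 = 13 M⁻¹, k4 = 0.73 M⁻¹ s⁻¹)

substrate 0.26 M; capture agent 0.0260 M; gas 83 mM (held); time 50 min

- which holds at 50 min: what has brought the reaction to rest, or that it has not come to rest (it is still moving / forward and back rates have come level)
- the product standing at 50 min, as a percentage of the substrate charged
- the trapped intermediate standing at 50 min, as a percentage of the substrate charged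

- at the start none of coupling partner is dissolved
- the reaction counts as stopped when no species that holds the substrate changes by six tenths of a point or more over the second half of the time
- run time (flask): 50 min

Treat the reversible steps as level, because the relaxation half-life of adduct and product is 0.143 min and that of substrate and adduct, with the coupling partner held, is 0.0990 min, each short against the 50 min of the run, and take the coupling partner at the 83 mM that the gas holds. Each part of substrate then stands beside 1.08 parts of adduct and 43.2 parts of product, so carry one number, the product's share of the untrapped pool 95.4%; the adduct's share is 2.39%.

Now set this flask beside the neighbour charged with a quarter of its capture agent. The reckoned share is the same in these two flasks, so the reckoning parts them by what capture withdraws for good: a ceiling of 10.0% of the charge here and 2.50% in the neighbour, the capture agent being the limiting reagent for trapping, with less of it charged than of substrate.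

Seen from the capture agent, take the adduct as a steady partner at its share of the pool, so that the loss is pseudo-first-order, with a half-life of 6.68 min in this flask and 6.16 min in the neighbour, each shorter than the run. This flask and the neighbour are therefore reckoned to come close to their ceilings within the run, with the remainder in the pool.

Early on, the product is made through the adduct, and for that first-order step the excess of adduct summed over time is the product made divided by 0.079 s⁻¹; count that passage as a factor of 0.416 on the capture agent. For this flask, reckon 3.11% of the charged capture agent left at half time and 0.232% at the end, so the trapped share is reckoned to move 0.29 percentage points over the second half, less than the mark for rest.

Commit for this flask to forward and back rates have come level, with trapped intermediate at 9.98% and product at 85.9%.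

The forecast says forward and back rates have come level, with 85.9% of product and 9.97% of trapped intermediate, and holds that “Capture is slow and irreversible”.

The simulated flask gives forward and back rates have come level, with 85.9% of product and 9.98% of trapped intermediate. The largest change of a share in this flask over the second half is 0.3 points. Now use the share on the neighbour: 95.4% of the 97.5% left untrapped gives 93.0% of product, and that neighbour stands at 93.0%.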